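The runs were computed for substances that don't exist, noise included.

1. I decided to hold every flask against a single yardstick instead of guessing each one separately, and I took as its zero the plainest case, in which each catalyst simply repeats its pace from Thursday's run.

| flask | substrate | partner | free catalyst | remark | time |
|---|---|---|---|---|---|
| Thursday's | 30 mM | 36 mM (fed, over 4.0 min) | 38 µM | run made earlier |  |
| ochre | 20 mM | 20.0 mM (fed, over 4.0 min) | 120 µM |  | 15 min |
| amber | 20 mM | 36.0 mM (fed, over 4.0 min) | 38 µM |  | 15 min |
| red | 20 mM | 100 mM (fed, over 4.0 min) | 38 µM |  | 15 min |
| grey | 20 mM | 10.0 mM (fed, over 2.5 min) | 38 µM |  | 15 min |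
| teal | 20 mM | 25.0 mM (fed, over 12 min) | 12 µM |  | 15 min |

Thursday's run (percent of the substrate charged)

| time / min | product / % |
|---|---|
| 0.500 | 0 |
| 1.33 | 4 |
| 2.50 | 3 |
| 4.00 | 6 |
| 5.00 | 7 |
| 8.00 | 14 |
| 10.0 | 14 |

(scatter of a reading: 1.5 percentage points)

* all flasks from highest to lowest amount of product, in percent of the substrate charged, at 15 min (ochre / amber / red / grey / teal)
* the amount of product, in percent of the substrate charged of the flask you put first, at 15 min
* the amount of product, in percent of the substrate charged of the flask you put last, at 15 min

- reactions considered so far: partner + free catalyst <-> catalyst intermediate A; substrate + catalyst intermediate A <-> catalyst intermediate B; catalyst intermediate B <-> catalyst intermediate C; catalyst intermediate C -> by-product + catalyst intermediate D; catalyst intermediate D -> free catalyst + product; partner -> decomposed reagent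
- no earlier run changes the charge of free catalyst; that part of a forecast is a guess

2. Thursday's run read product at 14% of its substrate at 10.0 min, which is 0.420 mM min⁻¹ on average, so I took the turnover frequency f, product made per minute per catalyst charged, as 11.1 min⁻¹, a reading that carries the scatter of 1.5 percentage points.

3. I called b = f·c·t/S the budget, where c is the catalyst charged, t the time and S the substrate charged, so that b is the percent of substrate made at Thursday's pace.

4. Amber looked nearly like Thursday's run, with the same partner, catalyst and feed but 20 mM of substrate against 30 mM. At f, my reckoning gave amber 6.30 mM of product by 15 min, so its budget was 31.5%, and each millimolar counted 1.50 times as many percent on amber's smaller charge.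

5. By my own reckoning ochre's budget of 99.5% was larger than teal's 9.95%, so I put ochre first and teal last, while amber, red and grey tied at 31.5%.

6. The forecast gave ochre > red > amber > grey > teal, with 62% for the first flask and 8% for the last, and it expected of red that “extra partner helps little”; for ochre its number stood below my budget.

7. The flasks gave ochre > red > amber > grey > teal, with 41.6% and 5.63%, so the forecast's order held, and its first flask stood 20 points too high.

    partner + free catalyst ⇌ catalyst intermediate A (K = 21.0 M⁻¹, k = 2600 M⁻¹ min⁻¹)
    substrate + catalyst intermediate A ⇌ catalyst intermediate B (K = 35.0 M⁻¹, k = 4600 M⁻¹ min⁻¹)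
    catalyst intermediate B ⇌ catalyst intermediate C (K = 4.50, k = 880 min⁻¹)
    catalyst intermediate C → by-product + catalyst intermediate D (k = 59.0 min⁻¹)
    catalyst intermediate D → free catalyst + product (k = 1600 min⁻¹)
    partner → decomposed reagent (k = 0.0510 min⁻¹)

8. Ochre delivered 0.418 of its budget, and its neighbour charged with 0.30 mM of free catalyst, whose budget at f = 11.1 min⁻¹ was 250%, gave 65.2%, so Thursday's pace per catalyst did not carry over to ochre or to that neighbour. At 15.0 min, ochre held 87.9% of its catalyst as free catalyst, and the main reason for ochre's missing product was the way back from catalyst intermediate A to partner and free catalyst, which accounted for 50% of what was missing. Run without that way back, ochre rose from 41.6% to 71.0%.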